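**Analysis of the target**

Maackiaflavanone A (21) is a flavanone. Ring A (C4a to C8a) carries a free 5-OH, a 7-OMe and a prenyl group at C8. Ring C is the dihydropyranone O1–C2–C3–C4 fused to ring A at C4a/C8a. Ring B at C2 is a 2'-hydroxyphenyl ring fused at C4'/C5' to a 2,2-dimethylpyran, that is, a linear 7-hydroxy-2,2-dimethyl-2H-chromen-6-yl group. The only stereocentre is C2, with (S) configuration, so there is no relative stereochemistry to control, only absolute configuration. C2 is a benzylic ether carbon attached to a ring B that is oxygenated ortho and para to it, and it lies β to the C4 ketone. The C2–O1 bond can therefore open by ionisation under acid, by retro-oxa-Michael reaction under base, or through a quinone methide once the 2'-phenol is deprotonated, and each of these racemises the centre. The chromene double bond (an electron-rich styrene) and the prenyl group are acid-sensitive. Three regiochemical questions add to the difficulty: prenyl at C8 and not C6, O5 free but O7 methylated, and a linear rather than angular chromene. The strategy rests on the fact that O1–C8a–C4a–C4 is the four-atom heterodiene of an ortho-quinone methide of ring A, while C2=C3 is a vinyl group on ring B, so ring C maps onto an oxa-[4+2] union of the two aromatic halves.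

**Retrosynthetic reasoning**

21 back to 20. The last bond cut is O2'–Si. The 2'-oxygen has to be masked throughout, because a free ortho-hydroxystyrene would divert the key step and a 2'-phenoxide promotes opening of ring C. A bulky silyl ether is chosen because it can be removed at the end with buffered fluoride, conditions under which neither the olefins nor C2 are at risk.

20 back to 19. The O5–CH3 bond is cut. Carrying O5 as a methyl ether keeps ring A electron-rich for the key step and leaves only one phenol (the future O1) free. Once the C4 ketone exists, O5 is the only methoxy group that can chelate a Lewis acid together with the carbonyl, so it can be released selectively while the 7-OMe stays.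

19 back to 17 through 18. Here no skeletal bond is cut; the C4 oxidation level is adjusted. The ketone 19 comes from the benzylic alcohol 18, which in turn arises by exchange of the C4 methyl ether of 17 in aqueous acid. This ether is a 2,4,6-trioxygenated benzylic ether and ionises much more easily than anything else in the molecule. The C4 stereocentre of 17 is thereby erased, so only C2 has to be right.

17 back to 6 and 14. The C3–C4 and O1–C2 bonds are cut together. This is the only disconnection of ring C that joins two aromatic halves of similar size, each already carrying its full substitution (prenyl, both methoxy groups, chromene, silyl ether). It also creates C2 in the ring-forming event rather than in a separate, reversible cyclisation of an open-chain enone. In the forward sense the aldehyde 6 is turned by an orthoformate into the acetal 15. A chiral confined Brønsted acid ionises 15 to the oxocarbenium ion 16, and the vinyl group of 14 adds across the O1/C4 termini. The reaction must select one face at C2, must use the vinyl group in preference to the chromene and prenyl olefins, and must run under acid mild enough to spare the product.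

6 back to 4, 3 and 1 (with 2 and 5). The prenyl side chain is cut at its C2''=C3'' double bond (cross-metathesis of the allyl compound 4 with 5) and then at the aryl–CH2 bond (Claisen rearrangement of the allyl ether 3, made from 1 and 2). Direct C-prenylation of a phloroglucinol-type ring gives mixtures of ortho, para and O-alkylation. The sigmatropic route can only deliver carbon to the single free position ortho to the phenol, which is exactly the future C8.

14 back to 13, 12 and 11. The vinyl group is cut at its double bond (methylenation of aldehyde 13), the silyl ether at O–Si (12), and the formyl group at the aryl–CHO bond (ortho-formylation of phenol 11). The phenol directs the new carbon to the less hindered of its two ortho positions, C6, which is the position needed for the linear chromene.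

11 back to 9 (through 10) and then to 7 and 8. The chromene double bond is traced to the ketone 9 by reduction and dehydration. Compound 9 is cut at the aryl–acyl bond and the O1–C2 bond into 7 and 8. Building the pyran ring by acylation para to one hydroxy group of 7, followed by oxa-Michael closure, fixes the 7-hydroxy regiochemistry unambiguously. Direct chromenylation of resorcinol-type substrates tends to occur between the two oxygens and would give the wrong (5-hydroxy or angular) series.

**Alternatives that were turned down**

Alternative 1: Ring A is built rather than bought. The C4a–C5 bond is cut, which unfolds ring A into a polyketide-like chain stored as the 4-methoxypyran-2-one A1. In the forward direction a methanolic magnesium alkoxide would open the lactone of A1 to a methoxy dioxo ester. Its doubly activated methylene would condense onto the ester (intramolecular Claisen condensation) and aromatise to the chalcone A2, and ring C would follow by oxa-Michael closure.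
- For: it imitates the biosynthesis. The enol ether of A1 becomes the 7-OMe while both flanking oxygens emerge free, so the O5/O7 differentiation costs nothing. On this point it is better than the chosen route, which needs a chelation-controlled demethylation.
- Against: A2 has neither the C8 prenyl group nor the stereocentre. Prenylation afterwards has to distinguish C6 from C8, or, on A2 itself, makes the two hydroxy groups different without controlling which one closes ring C. C2 would have to be set by an enantioselective oxa-Michael closure of a 2',6'-dihydroxychalcone, a reversible reaction without an activating group, so the ee can leak away through the same equilibrium. The enone of A1 is exposed to the alkoxide during folding, A1 needs several steps of its own, and the MOM ether must finally be removed with acid next to the chromene.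
- Comparison: the chosen strategy has the prenyl group in place before ring C exists and creates C2 while closing the ring, at the price of one late demethylation.

Alternative 2: Ring C is cut at O1–C8a and C4–C4a, giving an aryne of ring A and a pre-formed chain O1–C2–C3–C4. In the forward direction fluoride would release the aryne from the silyl triflate A3. The alkoxide of the (S)-β-hydroxy ester A4 would add at C8a, and the aryl anion at C4a would acylate on the ester to give the flavanone A5.
- For: the stereocentre comes from A4, which established asymmetric aldol or keto-ester reduction chemistry can supply. In stereochemical certainty this is stronger than the chosen route. The product is already at the ketone oxidation level, and the C5 methoxy group polarises the aryne so that the alkoxide adds at the remote carbon C8a, as needed.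
- Against: A3 is a penta-substituted arene with silyl, triflate and prenyl groups on adjacent carbons, which needs a long regiocontrolled synthesis. The alkoxide of A4 is a benzylic β-alkoxide of an ester on an electron-rich ring; under basic fluoride conditions it can undergo retro-aldol cleavage or dehydrate to the cinnamate, which both erode ee and consume material. The aryne can also be intercepted by ene reaction with the prenyl or chromene olefins, and the attacked carbon is flanked by the prenyl group. A5 still needs the same 5-O-demethylation plus an acidic MOM removal.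
- Comparison: the chosen route gives up the certainty of a pre-made stereocentre but reaches its two partners in three and five steps from simple aromatics and creates chirality catalytically.

Alternative 3: Ring A is cut at C8–C8a and C4a–C5 and grown onto a pre-formed chiral ring C. In the forward direction the electron-rich diene A6 would add across C5=C6 of the (S)-sulfinyl dihydropyranone A7. Loss of the sulfinyl group as a sulfenic acid and of one methoxy group as the alcohol would aromatise the adduct to A8.
- For: A8 has 5-OH free, 7-OMe and the C8 prenyl group directly and is one deprotection from the target. In endgame economy this is the strongest of all four plans. C2 would come from an established asymmetric hetero-Diels–Alder reaction.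
- Against: the dienophile is a vinylogous ester whose C6 is electron-rich, so it depends on the sulfinyl group for activation. The diene A6 carries the prenyl group on its reacting terminus, which slows the cycloaddition and makes it depend on diene geometry. The heat needed can open the dihydropyranone by retro-oxa-Michael reaction and racemise C2. A7 and A6 together need about as many steps as the whole chosen route, and the MOM group must again be removed with acid.
- Comparison: the chosen route has a longer endgame but a far shorter approach to the key step, and its risk is concentrated in one catalytic reaction rather than spread over a sluggish cycloaddition and a fragile dienophile.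

Key step: step 9

Assumption: the sense of induction of the confined acid cannot be predicted; whichever catalyst enantiomer leads to (2S) is to be used.
Assumption: 17 is drawn as the 2,4-cis isomer; its C4 epimer would be carried through in the same way, because C4 becomes the carbonyl carbon.

**Route**

Step 1
Reactants: 1 2-hydroxy-4,6-dimethoxybenzaldehyde; 2 allyl bromide
Product: 3 2-(allyloxy)-4,6-dimethoxybenzaldehyde
Conditions: K2CO3, DMF, 60 °C
Reagents that add atoms: none
Why: Williamson O-alkylation of the only phenol; DMF and gentle heating overcome the hydrogen bond to the aldehyde.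

Step 2
Reactants: 3 2-(allyloxy)-4,6-dimethoxybenzaldehyde
Product: 4 3-allyl-2-hydroxy-4,6-dimethoxybenzaldehyde
Conditions: N,N-diethylaniline, 190 °C
Reagents that add atoms: none
Why: Aromatic Claisen rearrangement; the [3,3] shift can end productively only at C3, the single free ortho position of the allyloxy group, and tautomerisation restores the phenol, so the side chain is fixed between the hydroxy and the 4-methoxy group.

Step 3
Reactants: 4 3-allyl-2-hydroxy-4,6-dimethoxybenzaldehyde; 5 2-methylbut-2-ene
Product: 6 2-hydroxy-4,6-dimethoxy-3-(3-methylbut-2-en-1-yl)benzaldehyde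
Conditions: second-generation Grubbs catalyst RuCl2(=CHPh)(PCy3)(H2IMes) (3 mol %), 2-methylbut-2-ene/CH2Cl2, 40 °C, sealed tube
Reagents that add atoms: none
Why: Olefin cross-metathesis of a terminal alkene with an excess of a trisubstituted alkene converts allyl into prenyl and releases a volatile alkene; free phenols and aldehydes are tolerated by the ruthenium carbene.

Step 4
Reactants: 7 resorcinol; 8 3-methylbut-2-enoic acid
Product: 9 7-hydroxy-2,2-dimethylchroman-4-one
Conditions: P2O5/MeSO3H (Eaton's reagent), 70 °C
Reagents that add atoms: none
Why: Friedel–Crafts acylation at C4 of resorcinol followed by intramolecular oxa-Michael addition of the ortho hydroxy group; this sequence places the pyran oxygen and the remaining phenol in the relationship needed for the linear chromene.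

Step 5
Reactants: 9 7-hydroxy-2,2-dimethylchroman-4-one
Product: 11 2,2-dimethyl-2H-chromen-7-ol, via 2,2-dimethylchromane-4,7-diol 10 (not isolated)
Conditions: NaBH4, MeOH, 0 °C to rt; crude, then p-TsOH·H2O (cat.), toluene, 60 °C
Reagents that add atoms: none
Why: Hydride reduction of the aryl ketone, then acid-catalysed dehydration of the para-hydroxybenzylic alcohol, which ionises readily and loses a proton from C3 to give the conjugated chromene.

Step 6
Reactants: 11 2,2-dimethyl-2H-chromen-7-ol
Product: 12 7-hydroxy-2,2-dimethyl-2H-chromene-6-carbaldehyde
Conditions: (CH2O)n, MgCl2, Et3N, MeCN, reflux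
Reagents that add atoms: paraformaldehyde (formaldehyde), C=O
Why: Magnesium phenoxide-directed ortho-formylation (Casnati–Skattebøl formylation); of the two ortho positions C6 is open while C8 is flanked by the pyran oxygen, so, as with other 3-alkoxyphenols, the 6-aldehyde should be formed; the basic medium leaves the chromene untouched.

Step 7
Reactants: 12 7-hydroxy-2,2-dimethyl-2H-chromene-6-carbaldehyde
Product: 13 2,2-dimethyl-7-(triisopropylsilyloxy)-2H-chromene-6-carbaldehyde
Conditions: iPr3SiOTf, 2,6-lutidine, CH2Cl2, 0 °C
Reagents that add atoms: triisopropylsilyl trifluoromethanesulfonate, CC(C)[Si](OS(=O)(=O)C(F)(F)F)(C(C)C)C(C)C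
Why: O-silylation; the silyl triflate is needed because the phenol is hydrogen-bonded to the aldehyde, and the bulky silyl ether withstands the ylide and the mild acids used later.

Step 8
Reactants: 13 2,2-dimethyl-7-(triisopropylsilyloxy)-2H-chromene-6-carbaldehyde
Product: 14 6-ethenyl-2,2-dimethyl-7-(triisopropylsilyloxy)-2H-chromene
Conditions: Ph3PCH3Br, KOtBu, THF, 0 °C
Reagents that add atoms: methyltriphenylphosphonium bromide (as its ylide), C[P+](c1ccccc1)(c1ccccc1)c1ccccc1.[Br-]
Why: Wittig methylenation of an aromatic aldehyde; the unstabilised ylide reacts quickly at 0 °C and does not attack the hindered aryl silyl ether.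

Step 9
Reactants: 6 2-hydroxy-4,6-dimethoxy-3-(3-methylbut-2-en-1-yl)benzaldehyde; 14 6-ethenyl-2,2-dimethyl-7-(triisopropylsilyloxy)-2H-chromene
Product: 17 (2S,4S)-2-[2,2-dimethyl-7-(triisopropylsilyloxy)-2H-chromen-6-yl]-4,5,7-trimethoxy-8-(3-methylbut-2-en-1-yl)chromane, via dimethyl acetal 15 (not isolated), via O-methyl oxocarbenium ion 16 (not isolated)
Conditions: HC(OMe)3 (1.5 equiv), the enantiomer of the C2-symmetric imidodiphosphoric acid HN[P(O)(O2C20H10Ar2)]2 (Ar = 2,4,6-Et3C6H2 at the 3,3'-positions of each binaphthyl, 5 mol %) that gives the (2S)-chromane, 5 Å MS, CH2Cl2, −40 °C; Et3N quench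
Reagents that add atoms: trimethyl orthoformate, COC(OC)OC
Why: Proposed new method: the orthoformate converts 6 into the acetal 15, which the chiral acid ionises to the oxocarbenium ion 16, an O-protonated ortho-quinone methide that stays paired with the confined anion through its phenolic O–H; the CH2 terminus of the vinyl group of 14 attacks C4 (C3–C4 bond) and the ring B-stabilised benzylic cation at C2 is captured by the phenol oxygen (O1–C2 bond), a polar, asynchronous or stepwise oxa-[4+2] annulation. The closest known reaction types are the achiral acid-promoted three-component coupling of salicylaldehydes, orthoformates and styrenes to 4-alkoxy-2-arylchromans and the intramolecular oxa-[4+2] cyclisations of salicylaldehyde-derived oxocarbenium ions under confined chiral imidodiphosphoric acids; an intermolecular enantioselective version with a styrene has not been shown. Ring C, the only ring closed, is a six-membered ring made from two bonds, the second being a 6-exo-type capture by O1 of a cationic centre whose stabilising aryl group lies outside the new ring. C4 is fixed in the C–C bond formation and C2 in the C–O closure, both inside the pocket of the anion that is hydrogen-bonded to O1–H, so the catalyst antipode decides the (2S) configuration; a compact arrangement with the aryl group under the oxocarbenium unit should give the 2,4-cis isomer, but C4 is erased later and only C2 counts. The step needs chemoselectivity for the vinyl group over the chromene and prenyl double bonds, which is secured because the vinyl terminus is unsubstituted and conjugated to the para pyran oxygen, whereas chromene C3 is neopentyl-like and the prenyl olefin is not aryl-conjugated. Regioselectivity follows from polarity, the nucleophilic CH2 bonding to the cationic C4 and the oxygen to the benzylic cation. The three oxygens of ring A allow ionisation by a weak acid at low temperature, which is what the chromene, the ortho-prenyl phenol and the ionisable C2–O1 bond of the product require, and the amine quench before warming prevents erosion of C2.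

Step 10
Reactants: 17 (2S,4S)-2-[2,2-dimethyl-7-(triisopropylsilyloxy)-2H-chromen-6-yl]-4,5,7-trimethoxy-8-(3-methylbut-2-en-1-yl)chromane
Product: 18 (2S)-2-[2,2-dimethyl-7-(triisopropylsilyloxy)-2H-chromen-6-yl]-5,7-dimethoxy-8-(3-methylbut-2-en-1-yl)chroman-4-ol (both C4 epimers)
Conditions: pyridinium p-toluenesulfonate (cat.), THF/H2O (4:1), high dilution, rt
Reagents that add atoms: water, O
Why: SN1 solvolysis; the C4 ether ionises to a 2,4,6-trioxygenated benzylic cation far more readily than the C2–O1 bond or the silyl ether react, and water in large excess under dilution captures it; C2 is not involved and both C4 epimers are used.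

Step 11
Reactants: 18 (2S)-2-[2,2-dimethyl-7-(triisopropylsilyloxy)-2H-chromen-6-yl]-5,7-dimethoxy-8-(3-methylbut-2-en-1-yl)chroman-4-ol
Product: 19 (2S)-2-[2,2-dimethyl-7-(triisopropylsilyloxy)-2H-chromen-6-yl]-5,7-dimethoxy-8-(3-methylbut-2-en-1-yl)chroman-4-one
Conditions: Dess–Martin periodinane, pyridine, CH2Cl2, 0 °C to rt
Reagents that add atoms: none
Why: Dess–Martin oxidation of a secondary benzylic alcohol; the pyridine buffer keeps the acetic acid formed from ionising C4 or C2, and the olefins are inert to the reagent.

Step 12
Reactants: 19 (2S)-2-[2,2-dimethyl-7-(triisopropylsilyloxy)-2H-chromen-6-yl]-5,7-dimethoxy-8-(3-methylbut-2-en-1-yl)chroman-4-one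
Product: 20 (2S)-2-[2,2-dimethyl-7-(triisopropylsilyloxy)-2H-chromen-6-yl]-5-hydroxy-7-methoxy-8-(3-methylbut-2-en-1-yl)chroman-4-one
Conditions: MgI2·OEt2 (3 equiv), THF, 50 °C; aq. NH4Cl
Reagents that add atoms: none
Why: Chelation-controlled O-demethylation; magnesium bound between the C4 carbonyl and O5 activates only that methyl group for attack by iodide, as known for 5-methoxy-8-prenylflavanones, while the 7-OMe, the prenyl group and the silyl ether are not affected.

Step 13
Reactants: 20 (2S)-2-[2,2-dimethyl-7-(triisopropylsilyloxy)-2H-chromen-6-yl]-5-hydroxy-7-methoxy-8-(3-methylbut-2-en-1-yl)chroman-4-one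
Product: 21 maackiaflavanone A, (2S)-5-hydroxy-2-(7-hydroxy-2,2-dimethyl-2H-chromen-6-yl)-7-methoxy-8-(3-methylbut-2-en-1-yl)chroman-4-one
Conditions: Bu4NF, AcOH (1:1), THF, 0 °C
Reagents that add atoms: none
Why: Fluoride-induced cleavage of the aryl silyl ether; the acetic acid buffer protonates the 2'-phenoxide as it forms, so that neither quinone methide formation nor retro-oxa-Michael opening can racemise C2.

**Compound list**

1 | 2-hydroxy-4,6-dimethoxybenzaldehyde | COc1cc(OC)c(C=O)c(O)c1 | starting material
2 | allyl bromide | C=CCBr | starting material
3 | 2-(allyloxy)-4,6-dimethoxybenzaldehyde | COc1cc(OC)c(C=O)c(OCC=C)c1 | intermediate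
4 | 3-allyl-2-hydroxy-4,6-dimethoxybenzaldehyde | COc1cc(OC)c(C=O)c(O)c1CC=C | intermediate
5 | 2-methylbut-2-ene | CC=C(C)C | starting material
6 | 2-hydroxy-4,6-dimethoxy-3-(3-methylbut-2-en-1-yl)benzaldehyde | COc1cc(OC)c(C=O)c(O)c1CC=C(C)C | intermediate
7 | resorcinol | Oc1cccc(O)c1 | starting material
8 | 3-methylbut-2-enoic acid | CC(C)=CC(=O)O | starting material
9 | 7-hydroxy-2,2-dimethylchroman-4-one | CC1(C)CC(=O)c2ccc(O)cc2O1 | intermediate
10 | 2,2-dimethylchromane-4,7-diol (racemic) | CC1(C)CC(O)c2ccc(O)cc2O1 | intermediate (not isolated)
11 | 2,2-dimethyl-2H-chromen-7-ol | CC1(C)C=Cc2ccc(O)cc2O1 | intermediate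
12 | 7-hydroxy-2,2-dimethyl-2H-chromene-6-carbaldehyde | CC1(C)C=Cc2cc(C=O)c(O)cc2O1 | intermediate
13 | 2,2-dimethyl-7-(triisopropylsilyloxy)-2H-chromene-6-carbaldehyde | CC1(C)C=Cc2cc(C=O)c(O[Si](C(C)C)(C(C)C)C(C)C)cc2O1 | intermediate
14 | 6-ethenyl-2,2-dimethyl-7-(triisopropylsilyloxy)-2H-chromene | C=Cc1cc2C=CC(C)(C)Oc2cc1O[Si](C(C)C)(C(C)C)C(C)C | intermediate
15 | 2-(dimethoxymethyl)-3,5-dimethoxy-6-(3-methylbut-2-en-1-yl)phenol | COc1cc(OC)c(C(OC)OC)c(O)c1CC=C(C)C | intermediate (not isolated)
16 | [2-hydroxy-4,6-dimethoxy-3-(3-methylbut-2-en-1-yl)benzylidene](methyl)oxonium, ion pair with the catalyst anion | COc1cc(OC)c(C=[O+]C)c(O)c1CC=C(C)C | intermediate (not isolated)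
17 | (2S,4S)-2-[2,2-dimethyl-7-(triisopropylsilyloxy)-2H-chromen-6-yl]-4,5,7-trimethoxy-8-(3-methylbut-2-en-1-yl)chromane | COc1cc(OC)c2c(c1CC=C(C)C)O[C@H](c1cc3c(cc1O[Si](C(C)C)(C(C)C)C(C)C)OC(C)(C)C=C3)C[C@@H]2OC | intermediate
18 | (2S)-2-[2,2-dimethyl-7-(triisopropylsilyloxy)-2H-chromen-6-yl]-5,7-dimethoxy-8-(3-methylbut-2-en-1-yl)chroman-4-ol (both C4 epimers) | COc1cc(OC)c2c(c1CC=C(C)C)O[C@H](c1cc3c(cc1O[Si](C(C)C)(C(C)C)C(C)C)OC(C)(C)C=C3)CC2O | intermediate
19 | (2S)-2-[2,2-dimethyl-7-(triisopropylsilyloxy)-2H-chromen-6-yl]-5,7-dimethoxy-8-(3-methylbut-2-en-1-yl)chroman-4-one | COc1cc(OC)c2c(c1CC=C(C)C)O[C@H](c1cc3c(cc1O[Si](C(C)C)(C(C)C)C(C)C)OC(C)(C)C=C3)CC2=O | intermediate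
20 | (2S)-2-[2,2-dimethyl-7-(triisopropylsilyloxy)-2H-chromen-6-yl]-5-hydroxy-7-methoxy-8-(3-methylbut-2-en-1-yl)chroman-4-one | COc1cc(O)c2c(c1CC=C(C)C)O[C@H](c1cc3c(cc1O[Si](C(C)C)(C(C)C)C(C)C)OC(C)(C)C=C3)CC2=O | intermediate
21 | maackiaflavanone A, (2S)-5-hydroxy-2-(7-hydroxy-2,2-dimethyl-2H-chromen-6-yl)-7-methoxy-8-(3-methylbut-2-en-1-yl)chroman-4-one | COc1cc(O)c2c(c1CC=C(C)C)O[C@H](c1cc3c(cc1O)OC(C)(C)C=C3)CC2=O | target

**Step count and risks**

Total step count: 13. Longest linear sequence: 10 steps (7 and 8 to 21 through 9, 11, 12, 13, 14, 17, 18, 19 and 20); the aldehyde branch (1 to 6) has 3 steps.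

Least certain steps:

Step 9 (key step).
- Risk: insufficient facial discrimination in the ring closure at C2, because the anion has to control a cation that is two bonds away from its hydrogen-bond anchor.
- Risk: erosion of enantiopurity by reversible opening of the C2–O1 bond of the product.
- Risk: competing attack of the cation on the chromene double bond, acid-induced cyclisation of the prenyl phenol, or Friedel–Crafts oligomerisation through re-ionisation at C4.
- A more acidic N-triflyl analogue of the catalyst would be tried first if ionisation is too slow.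
- Fallback (known chemistry): setting out from 6 and 14, the annulation is run with an achiral acid ((PhO)2P(O)OH, HC(OMe)3, CH2Cl2, −20 °C), a known three-component chroman synthesis that proceeds through 15 and 16. It gives the racemic 2-[2,2-dimethyl-7-(triisopropylsilyloxy)-2H-chromen-6-yl]-4,5,7-trimethoxy-8-(3-methylbut-2-en-1-yl)chromane F1 as C4 epimers. Hydrolysis as in step 10 gives the racemic chroman-4-ol F2 and oxidation as in step 11 the racemic chroman-4-one F3. F3 has a single stereocentre and is separated by preparative HPLC on a chiral stationary phase (amylose tris(3,5-dimethylphenylcarbamate)). The (2S) enantiomer is 19, where the route is rejoined; the (2R)-chroman-4-one F4 is set aside.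

Step 12.
- Risk: Lewis acid-promoted opening of ring C (retro-oxa-Michael reaction to the chalcone, or ionisation of C2–O1 assisted by the electron-rich ring B) on warming, which racemises C2.
- Risk: addition of hydrogen iodide formed in traces to the prenyl or chromene olefin.
- Fallback: the unmasking of O5 is moved ahead of the key step.
  - Setting out from 6, MgI2·OEt2 in THF removes the methyl group next to the aldehyde and gives 2,6-dihydroxy-4-methoxy-3-(3-methylbut-2-en-1-yl)benzaldehyde F5.
  - iPr3SiCl and imidazole in CH2Cl2 at 0 °C silylate the less hindered hydroxy group, the one not flanked by the prenyl group, to give 2-hydroxy-4-methoxy-3-(3-methylbut-2-en-1-yl)-6-(triisopropylsilyloxy)benzaldehyde F6.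
  - Under the conditions of step 9, F6 passes through its dimethyl acetal 2-(dimethoxymethyl)-5-methoxy-6-(3-methylbut-2-en-1-yl)-3-(triisopropylsilyloxy)phenol F7 and the corresponding O-methyl oxocarbenium ion F8, and combines with 14 to give (2S,4S)-2-[2,2-dimethyl-7-(triisopropylsilyloxy)-2H-chromen-6-yl]-4,7-dimethoxy-8-(3-methylbut-2-en-1-yl)-5-(triisopropylsilyloxy)chromane F9.
  - Hydrolysis as in step 10 gives the chroman-4-ol F10 and oxidation as in step 11 the bis-silylated chroman-4-one F11.
  - Buffered fluoride as in step 13 removes both silyl groups from F11 and gives 21 directly, so no Lewis acid touches the flavanone.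

Step 10.
- Risk: the C4 cation loses a proton to give the flav-3-ene, or attacks C6 of a second ring A and oligomerises, before water captures it.
- Risk: an acid strong enough to ionise C4 at a useful rate also starts to open C2–O1.
- Fallback: setting out from 17, the alcohol stage is skipped. DDQ in wet CH2Cl2 at 0 °C abstracts hydride from C4, the most hydridic position (α to OMe and to the trioxygenated ring), and hydrolysis of the resulting oxocarbenium ion gives 19 directly. No new compound arises on this path (entry F0).

Step 6.
- Risk: formylation at C8 between the two oxygens instead of, or in addition to, C6.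
- Risk: phenol–formaldehyde condensation of the very electron-rich chromenol.
- Fallback: regiocontrol is switched from chelation to electrophilic substitution para to the pyran oxygen. Setting out from 11, silylation (iPr3SiCl, imidazole, DMF) gives [(2,2-dimethyl-2H-chromen-7-yl)oxy]triisopropylsilane F12. Vilsmeier–Haack formylation (POCl3, DMF, 0 °C; aq. NaOAc) then introduces the aldehyde at C6 and gives 13, where the route is rejoined.

**Further compounds**

F1 | step 9 | racemic 2-[2,2-dimethyl-7-(triisopropylsilyloxy)-2H-chromen-6-yl]-4,5,7-trimethoxy-8-(3-methylbut-2-en-1-yl)chromane (C4 epimers) | COc1cc(OC)c2c(c1CC=C(C)C)OC(c1cc3c(cc1O[Si](C(C)C)(C(C)C)C(C)C)OC(C)(C)C=C3)CC2OC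
F2 | step 9 | racemic 2-[2,2-dimethyl-7-(triisopropylsilyloxy)-2H-chromen-6-yl]-5,7-dimethoxy-8-(3-methylbut-2-en-1-yl)chroman-4-ol | COc1cc(OC)c2c(c1CC=C(C)C)OC(c1cc3c(cc1O[Si](C(C)C)(C(C)C)C(C)C)OC(C)(C)C=C3)CC2O
F3 | step 9 | racemic 2-[2,2-dimethyl-7-(triisopropylsilyloxy)-2H-chromen-6-yl]-5,7-dimethoxy-8-(3-methylbut-2-en-1-yl)chroman-4-one | COc1cc(OC)c2c(c1CC=C(C)C)OC(c1cc3c(cc1O[Si](C(C)C)(C(C)C)C(C)C)OC(C)(C)C=C3)CC2=O
F4 | step 9 | (2R)-2-[2,2-dimethyl-7-(triisopropylsilyloxy)-2H-chromen-6-yl]-5,7-dimethoxy-8-(3-methylbut-2-en-1-yl)chroman-4-one | COc1cc(OC)c2c(c1CC=C(C)C)O[C@@H](c1cc3c(cc1O[Si](C(C)C)(C(C)C)C(C)C)OC(C)(C)C=C3)CC2=O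
F0 | step 10 | none | none
F5 | step 12 | 2,6-dihydroxy-4-methoxy-3-(3-methylbut-2-en-1-yl)benzaldehyde | COc1cc(O)c(C=O)c(O)c1CC=C(C)C
F6 | step 12 | 2-hydroxy-4-methoxy-3-(3-methylbut-2-en-1-yl)-6-(triisopropylsilyloxy)benzaldehyde | COc1cc(O[Si](C(C)C)(C(C)C)C(C)C)c(C=O)c(O)c1CC=C(C)C
F7 | step 12 | 2-(dimethoxymethyl)-5-methoxy-6-(3-methylbut-2-en-1-yl)-3-(triisopropylsilyloxy)phenol | COc1cc(O[Si](C(C)C)(C(C)C)C(C)C)c(C(OC)OC)c(O)c1CC=C(C)C
F8 | step 12 | [2-hydroxy-4-methoxy-3-(3-methylbut-2-en-1-yl)-6-(triisopropylsilyloxy)benzylidene](methyl)oxonium, ion pair with the catalyst anion | COc1cc(O[Si](C(C)C)(C(C)C)C(C)C)c(C=[O+]C)c(O)c1CC=C(C)C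
F9 | step 12 | (2S,4S)-2-[2,2-dimethyl-7-(triisopropylsilyloxy)-2H-chromen-6-yl]-4,7-dimethoxy-8-(3-methylbut-2-en-1-yl)-5-(triisopropylsilyloxy)chromane | COc1cc(O[Si](C(C)C)(C(C)C)C(C)C)c2c(c1CC=C(C)C)O[C@H](c1cc3c(cc1O[Si](C(C)C)(C(C)C)C(C)C)OC(C)(C)C=C3)C[C@@H]2OC
F10 | step 12 | (2S)-2-[2,2-dimethyl-7-(triisopropylsilyloxy)-2H-chromen-6-yl]-7-methoxy-8-(3-methylbut-2-en-1-yl)-5-(triisopropylsilyloxy)chroman-4-ol (both C4 epimers) | COc1cc(O[Si](C(C)C)(C(C)C)C(C)C)c2c(c1CC=C(C)C)O[C@H](c1cc3c(cc1O[Si](C(C)C)(C(C)C)C(C)C)OC(C)(C)C=C3)CC2O
F11 | step 12 | (2S)-2-[2,2-dimethyl-7-(triisopropylsilyloxy)-2H-chromen-6-yl]-7-methoxy-8-(3-methylbut-2-en-1-yl)-5-(triisopropylsilyloxy)chroman-4-one | COc1cc(O[Si](C(C)C)(C(C)C)C(C)C)c2c(c1CC=C(C)C)O[C@H](c1cc3c(cc1O[Si](C(C)C)(C(C)C)C(C)C)OC(C)(C)C=C3)CC2=O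
F12 | step 6 | [(2,2-dimethyl-2H-chromen-7-yl)oxy]triisopropylsilane | CC1(C)C=Cc2ccc(O[Si](C(C)C)(C(C)C)C(C)C)cc2O1
A1 | alternative 1 | 4-methoxy-6-{(E)-4-[7-(methoxymethoxy)-2,2-dimethyl-2H-chromen-6-yl]-2-oxobut-3-en-1-yl}-2H-pyran-2-one | COC1=CC(=O)OC(CC(=O)/C=C/c2cc3C=CC(C)(C)Oc3cc2OCOC)=C1
A2 | alternative 1 | (E)-1-(2,6-dihydroxy-4-methoxyphenyl)-3-[7-(methoxymethoxy)-2,2-dimethyl-2H-chromen-6-yl]prop-2-en-1-one | COc1cc(O)c(C(=O)/C=C/c2cc3C=CC(C)(C)Oc3cc2OCOC)c(O)c1
A3 | alternative 2 | 3,5-dimethoxy-2-(3-methylbut-2-en-1-yl)-6-(trimethylsilyl)phenyl trifluoromethanesulfonate | COc1cc(OC)c([Si](C)(C)C)c(OS(=O)(=O)C(F)(F)F)c1CC=C(C)C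
A4 | alternative 2 | methyl (3S)-3-hydroxy-3-[7-(methoxymethoxy)-2,2-dimethyl-2H-chromen-6-yl]propanoate | COC(=O)C[C@H](O)c1cc2C=CC(C)(C)Oc2cc1OCOC
A5 | alternative 2 | (2S)-5,7-dimethoxy-2-[7-(methoxymethoxy)-2,2-dimethyl-2H-chromen-6-yl]-8-(3-methylbut-2-en-1-yl)chroman-4-one | COc1cc(OC)c2c(c1CC=C(C)C)O[C@H](c1cc3c(cc1OCOC)OC(C)(C)C=C3)CC2=O
A6 | alternative 3 | [(1,3-dimethoxy-7-methylocta-1,3,6-trien-1-yl)oxy]trimethylsilane | COC(O[Si](C)(C)C)=CC(OC)=CCC=C(C)C
A7 | alternative 3 | (2S)-2-[7-(methoxymethoxy)-2,2-dimethyl-2H-chromen-6-yl]-5-(phenylsulfinyl)-2,3-dihydro-4H-pyran-4-one | O=C1C[C@@H](c2cc3C=CC(C)(C)Oc3cc2OCOC)OC=C1S(=O)c1ccccc1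
A8 | alternative 3 | (2S)-5-hydroxy-7-methoxy-2-[7-(methoxymethoxy)-2,2-dimethyl-2H-chromen-6-yl]-8-(3-methylbut-2-en-1-yl)chroman-4-one | COc1cc(O)c2c(c1CC=C(C)C)O[C@H](c1cc3c(cc1OCOC)OC(C)(C)C=C3)CC2=O
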